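Start at the tail of the run.

| flask | starting material | partner | precatalyst | remark | time |
|---|---|---|---|---|---|
| red | 0.10 M | 0.070 M | 0.50 mM | the very flask that is asked about, followed so far |  |
| flask | 0.10 M | 0.0700 M | 0.50 mM |  | 12 d |

red run (percent of the starting material charged)

| time / d | isomer of the product / % | target / % |
|---|---|---|
| 0.333 | 10.6 | 8.8 |
| 0.833 | 18.6 | 5.2 |
| 1.67 | 24.8 | 3.0 |
| 2.50 | 27.2 | 1.7 |
| 4.00 | 27.7 | 1.8 |
| 5.00 | 28.0 | 1.1 |
| 6.00 | 28.0 | 0.5 |

(standard deviation of a reading: 0.5 percentage points)



- ratio of isomer of the product to target at 8.0 min
- ratio of isomer of the product to target at 12 d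

The red run is this same flask followed as far as 6.00 d; in it the isomer of the product levels off near 28.0% while the target sinks towards the noise, so I want a ratio that can be carried on to 12 d, as it could if the two products have come under thermodynamic rather than kinetic control. My first answer is the last reading alone, 28.0% over 0.5%, or 56.0, but put back into the run it asks for a target near 0.5% along the tail, whereas the reading at 4.00 d stands 1.3 percentage points above that, with a scatter of 0.5 points on a reading. So I go round again with the mean target of the last 3 readings, 1.13%, and define the plateau ratio Rp as the summed isomer of those readings over their summed target, which gives 24.6. Turned round, for this flask to end at 56.0 instead, the target would have to stand 0.63 points below that mean with the isomer unchanged, so Rp is my commitment and not a proof.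

The forecast says 0.02 at 8.0 min and 45 at 12 d, the latter “poorly bounded because target is near the noise”; my Rp is lower than that, and for the early ratio I offer no figure of my own, since the readings begin at 0.333 d.

The flask gives 0.140 at 8.0 min and 26.0 at 12 d. At 12.0 d the target is made at 0.959 of the rate at which it is used up, each step taken net. Put back once more, Rp turns the 24.6% of isomer in this flask into 1.000% of target, and the flask holds 0.946%.

    starting material + partner ⇌ target (K = 20.0 L mol⁻¹, k = 2.50 L mol⁻¹ h⁻¹)
    starting material + partner ⇌ isomer of the product (K = 420 L mol⁻¹, k = 0.340 L mol⁻¹ h⁻¹)
    target + catalyst ⇌ isomer of the product + catalyst, rate k3*[catalyst]*[target] forward; the back reaction follows from the equilibrium constant (k = 160 L mol⁻¹ h⁻¹)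
    partner ⇌ dormant form (K = 1.10, k = 0.720 h⁻¹)
    starting material + target → side product (k = 2.10 L mol⁻¹ h⁻¹)
    partner + precatalyst → catalyst + spent reagent (k = 27.0 L mol⁻¹ h⁻¹)

In the neighbour flask charged with 0.0020 M of precatalyst, Rp turns its 27.3% of isomer into 1.11% of target, a ratio of 24.6; the simulation gives 1.19% of target and a ratio of 22.9.

All runs were computed from invented constants, noise included.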